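**Retrosynthetic overview**
- The target is reached by removing a tosyl and a triisopropylsilyl (TIPS) group from a tetralin–oxolane. Its tetralin C1–C8a bond comes from acid isomerisation of the guaiacylmethyl oxolane of a 5,5'-linked bis-oxolane (third ring formed).
- Both oxolane O1–C2 bonds are made in one operation by a twofold Ag2O quinone-methide cycloetherification of an acyclic biaryl bis-triol (first two rings formed).
- The biaryl C5–C5' bond comes from Suzuki–Miyaura coupling of two 5-bromovanillyl triols that differ only in the second arylmethyl group, followed by hydrogenolysis of the two biaryl benzyl ethers.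
- Each triol comes from LiAlH4 reduction of a 2,3-bis(arylmethyl) (S)-malate: anti Fráter–Seebach alkylation of diethyl (S)-malate, then dioxolanone alkylation with retention.
- Feature: the oxolane O1–C2 bond and the tetralin C1–C8a bond both sit at a para-hydroxybenzylic carbon of the 5,5'-biaryl, and oxolane C3/C4 and tetralin C2/C3 are the same CH(CH2OH)–C(OH)(CH2–) unit, a (2S,3R)-2,3-dialkylmalate at the alcohol oxidation level.

Key step: step 20

Remark: a symmetric biaryl bis-dioxolanone could not receive two different arylmethyl groups selectively, so each half is built on its own 5-bromovanillyl unit (the aryl bromide tolerates LiAlH4) and the biaryl bond is made afterwards.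
Remark: the isovanillyl oxygen is carried as a tosylate (electron-withdrawing, no acidic hydrogen next to sulfur), the guaiacyl oxygen as a TIPS ether and the two biaryl oxygens as benzyl ethers; diethyl (S)-malate, 5-bromovanillin, vanillin and isovanillin are taken as commercial.

**Fragment common to both halves**

Step 1
Reactants: 1 5-bromovanillin
Product: 2 4-(benzyloxy)-3-bromo-5-methoxybenzaldehyde
Conditions: BnBr (1.2 equiv), K2CO3, DMF, 60 °C
Reagents that add atoms: benzyl bromide, BrCc1ccccc1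
Why: Williamson etherification of the acidic phenoxide; the benzyl ether survives every step up to the biaryl and is removed by hydrogenolysis just before the oxidation.

Step 2
Reactants: 2 4-(benzyloxy)-3-bromo-5-methoxybenzaldehyde
Product: 3 [4-(benzyloxy)-3-bromo-5-methoxyphenyl]methanol
Conditions: NaBH4, MeOH/THF, 0 °C
Reagents that add atoms: none
Why: Borohydride reduction of the aldehyde, which leaves the aryl bromide and the ether untouched.

Step 3
Reactants: 3 [4-(benzyloxy)-3-bromo-5-methoxyphenyl]methanol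
Product: 4 2-(benzyloxy)-1-bromo-5-(bromomethyl)-3-methoxybenzene
Conditions: PBr3 (0.4 equiv), CH2Cl2, 0 °C
Reagents that add atoms: phosphorus tribromide, BrP(Br)Br
Why: Bromination of the benzylic alcohol through its phosphite ester (SN2 by bromide).

Step 4
Reactants: 5 diethyl (S)-malate; 4 2-(benzyloxy)-1-bromo-5-(bromomethyl)-3-methoxybenzene
Product: 6 diethyl (2S,3R)-3-{[4-(benzyloxy)-3-bromo-5-methoxyphenyl]methyl}-2-hydroxybutanedioate
Conditions: LiN(SiMe3)2 (2.2 equiv), THF, −78 → −20 °C; then 4 (0.9 equiv), −78 → 0 °C; then 1 M HCl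
Reagents that add atoms: none
Why: Fráter–Seebach alkylation: the dilithium alkoxide–enolate chelate is attacked by the benzylic bromide on the face anti to the C2 alkoxide, which sets C3 as R (anti, 2S,3R) while C2 stays S; the minor syn epimer is removed by chromatography.

Step 5
Reactants: 6 diethyl (2S,3R)-3-{[4-(benzyloxy)-3-bromo-5-methoxyphenyl]methyl}-2-hydroxybutanedioate
Product: 7 (2S,3R)-3-{[4-(benzyloxy)-3-bromo-5-methoxyphenyl]methyl}-2-hydroxybutanedioic acid
Conditions: KOH (4 equiv), EtOH/H2O, rt; then HCl to pH 1, 0 °C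
Reagents that add atoms: potassium hydroxide, [K+].[OH-]
Why: Saponification of both esters at room temperature, where the dicarboxylate resists epimerisation at C3.

Step 6
Reactants: 7 (2S,3R)-3-{[4-(benzyloxy)-3-bromo-5-methoxyphenyl]methyl}-2-hydroxybutanedioic acid
Product: 8 (2R)-3-[4-(benzyloxy)-3-bromo-5-methoxyphenyl]-2-[(2S,4S)-2-tert-butyl-5-oxo-1,3-dioxolan-4-yl]propanoic acid
Conditions: t-BuCHO (3 equiv), TsOH·H2O (cat.), H2SO4 (cat.), CH2Cl2/pentane, reflux, Dean–Stark
Reagents that add atoms: pivalaldehyde, CC(C)(C)C=O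
Why: Seebach acetalisation of the α-hydroxy acid (self-regeneration of stereocentres): the five-membered dioxolanone is preferred over the six-membered dioxanone and equilibrates under acid to the cis isomer, so the acetal carbon is set S by the existing α-carbon.

**Fragment A (isovanillyl tosylate side)**

Step 7
Reactants: 9 isovanillin
Product: 10 5-formyl-2-methoxyphenyl 4-methylbenzenesulfonate
Conditions: TsCl, Et3N, DMAP (cat.), CH2Cl2, 0 °C → rt
Reagents that add atoms: 4-toluenesulfonyl chloride, Cc1ccc(cc1)S(=O)(=O)Cl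
Why: Sulfonylation of the phenol gives an aryl tosylate that tolerates enolates, LiAlH4, palladium catalysis and acid, and that deactivates this ring in step 21.

Step 8
Reactants: 10 5-formyl-2-methoxyphenyl 4-methylbenzenesulfonate
Product: 11 5-(hydroxymethyl)-2-methoxyphenyl 4-methylbenzenesulfonate
Conditions: NaBH4, MeOH/THF, 0 °C
Reagents that add atoms: none
Why: Borohydride reduction of the aldehyde; the aryl sulfonate is inert.

Step 9
Reactants: 11 5-(hydroxymethyl)-2-methoxyphenyl 4-methylbenzenesulfonate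
Product: 12 5-(bromomethyl)-2-methoxyphenyl 4-methylbenzenesulfonate
Conditions: PBr3 (0.4 equiv), CH2Cl2, 0 °C
Reagents that add atoms: phosphorus tribromide, BrP(Br)Br
Why: Bromination of the benzylic alcohol through its phosphite ester.

Step 10
Reactants: 8 (2R)-3-[4-(benzyloxy)-3-bromo-5-methoxyphenyl]-2-[(2S,4S)-2-tert-butyl-5-oxo-1,3-dioxolan-4-yl]propanoic acid; 12 5-(bromomethyl)-2-methoxyphenyl 4-methylbenzenesulfonate
Product: 13 (2R)-3-[4-(benzyloxy)-3-bromo-5-methoxyphenyl]-2-[(2S,4S)-2-tert-butyl-4-{[4-methoxy-3-(tosyloxy)phenyl]methyl}-5-oxo-1,3-dioxolan-4-yl]propanoic acid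
Conditions: LiN(SiMe3)2 (2.2 equiv), THF, −78 °C; then 12 (1.3 equiv), −78 → −30 °C; then 1 M HCl, 0 °C
Reagents that add atoms: none
Why: Seebach dioxolanone alkylation: the first equivalent of base gives the carboxylate and the second the lactone enolate, which the benzylic bromide attacks on the face anti to the tert-butyl group (the face that carried H), so the quaternary carbon forms with retention.

Step 11
Reactants: 13 (2R)-3-[4-(benzyloxy)-3-bromo-5-methoxyphenyl]-2-[(2S,4S)-2-tert-butyl-4-{[4-methoxy-3-(tosyloxy)phenyl]methyl}-5-oxo-1,3-dioxolan-4-yl]propanoic acid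
Product: 14 (2S,3S)-3-{[4-(benzyloxy)-3-bromo-5-methoxyphenyl]methyl}-2-{[4-methoxy-3-(tosyloxy)phenyl]methyl}butane-1,2,4-triol
Conditions: LiAlH4 (4 equiv), THF, 0 °C → rt; then aqueous potassium sodium tartrate
Reagents that add atoms: none
Why: Hydride reduction of the carboxylic acid and of the acylal lactone, which opens to the tertiary alkoxide and pivalaldehyde (reduced to neopentyl alcohol); aryl bromide, aryl tosylate and benzyl ether should survive at this temperature and no stereocentre is touched.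

**Fragment B (guaiacyl TIPS side)**

Step 12
Reactants: 15 vanillin
Product: 16 3-methoxy-4-[(triisopropylsilyl)oxy]benzaldehyde
Conditions: TIPSCl, imidazole, DMF, rt
Reagents that add atoms: chlorotriisopropylsilane, CC(C)[Si](Cl)(C(C)C)C(C)C
Why: Silylation of the phenol blocks quinone-methide formation on this ring in step 20 while keeping the ring electron-rich for step 21.

Step 13
Reactants: 16 3-methoxy-4-[(triisopropylsilyl)oxy]benzaldehyde
Product: 17 {3-methoxy-4-[(triisopropylsilyl)oxy]phenyl}methanol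
Conditions: NaBH4, MeOH, 0 °C
Reagents that add atoms: none
Why: Borohydride reduction of the aldehyde; the hindered aryl silyl ether is stable.

Step 14
Reactants: 17 {3-methoxy-4-[(triisopropylsilyl)oxy]phenyl}methanol
Product: 18 [4-(bromomethyl)-2-methoxyphenoxy]triisopropylsilane
Conditions: PBr3 (0.4 equiv), Et2O, 0 °C; used at once
Reagents that add atoms: phosphorus tribromide, BrP(Br)Br
Why: Bromination of the benzylic alcohol through its phosphite ester; the reactive bromide is not stored.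

Step 15
Reactants: 8 (2R)-3-[4-(benzyloxy)-3-bromo-5-methoxyphenyl]-2-[(2S,4S)-2-tert-butyl-5-oxo-1,3-dioxolan-4-yl]propanoic acid; 18 [4-(bromomethyl)-2-methoxyphenoxy]triisopropylsilane
Product: 19 (2R)-3-[4-(benzyloxy)-3-bromo-5-methoxyphenyl]-2-[(2S,4S)-2-tert-butyl-4-({3-methoxy-4-[(triisopropylsilyl)oxy]phenyl}methyl)-5-oxo-1,3-dioxolan-4-yl]propanoic acid
Conditions: LiN(SiMe3)2 (2.2 equiv), THF, −78 °C; then 18 (1.3 equiv), −78 → −30 °C; then 1 M HCl, 0 °C
Reagents that add atoms: none
Why: Seebach dioxolanone alkylation as in step 10, with attack anti to the tert-butyl group and therefore retention at the new quaternary carbon.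

Step 16
Reactants: 19 (2R)-3-[4-(benzyloxy)-3-bromo-5-methoxyphenyl]-2-[(2S,4S)-2-tert-butyl-4-({3-methoxy-4-[(triisopropylsilyl)oxy]phenyl}methyl)-5-oxo-1,3-dioxolan-4-yl]propanoic acid
Product: 20 (2S,3S)-3-{[4-(benzyloxy)-3-bromo-5-methoxyphenyl]methyl}-2-({3-methoxy-4-[(triisopropylsilyl)oxy]phenyl}methyl)butane-1,2,4-triol
Conditions: LiAlH4 (4 equiv), THF, 0 °C → rt; then aqueous potassium sodium tartrate
Reagents that add atoms: none
Why: Hydride reduction of acid and acylal lactone as in step 11; the aryl TIPS ether and aryl bromide should survive.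

Step 17
Reactants: 20 (2S,3S)-3-{[4-(benzyloxy)-3-bromo-5-methoxyphenyl]methyl}-2-({3-methoxy-4-[(triisopropylsilyl)oxy]phenyl}methyl)butane-1,2,4-triol
Product: 21 (2S,3S)-3-{[4-(benzyloxy)-3-methoxy-5-(4,4,5,5-tetramethyl-1,3,2-dioxaborolan-2-yl)phenyl]methyl}-2-({3-methoxy-4-[(triisopropylsilyl)oxy]phenyl}methyl)butane-1,2,4-triol
Conditions: B2pin2 (1.5 equiv), Pd(dppf)Cl2 (5 mol%), KOAc (4 equiv), dioxane, 90 °C
Reagents that add atoms: bis(pinacolato)diboron, CC1(C)OB(OC1(C)C)B1OC(C)(C)C(C)(C)O1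
Why: Miyaura borylation of the aryl bromide under zerovalent palladium catalysis; free hydroxyls, silyl ether and benzyl ether tolerate KOAc in dioxane.

**Union, key step and endgame**

Step 18
Reactants: 14 (2S,3S)-3-{[4-(benzyloxy)-3-bromo-5-methoxyphenyl]methyl}-2-{[4-methoxy-3-(tosyloxy)phenyl]methyl}butane-1,2,4-triol; 21 pinacol boronate of fragment B
Product: 22 5,5'-linked biaryl bis-triol with both biaryl oxygens benzylated (isovanillyl tosylate on fragment A and guaiacyl TIPS ether on fragment B)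
Conditions: Pd(dppf)Cl2 (8 mol%), K3PO4 (3 equiv), dioxane/H2O (5:1), 80 °C
Reagents that add atoms: none
Why: Suzuki–Miyaura coupling of two partners that each carry one ortho substituent; the catalyst inserts into C–Br and not into the aryl C–OTs bond, and the hydroxyls need no protection.

Step 19
Reactants: 22 5,5'-linked biaryl bis-triol bis(benzyl ether)
Product: 23 acyclic 5,5'-biaryl bis-triol with both biaryl phenols free
Conditions: H2 (1 atm), Pd/C (10%), EtOAc/MeOH, rt
Reagents that add atoms: none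
Why: Hydrogenolysis of the two aryl benzyl ethers; aryl tosylate, aryl silyl ether and the hydroxyls are inert and no benzylic ether ring is present yet.

Step 20
Reactants: 23 acyclic 5,5'-biaryl bis-triol with both biaryl phenols free
Product: 27 5,5'-linked bis-oxolane tosylate TIPS ether (each oxolane 2S,3R,4S), via first quinone methide 24 (not isolated), via mono-oxolane 25 (not isolated), via second quinone methide 26 (not isolated)
Conditions: Ag2O (2.2 equiv), CH2Cl2/acetone (4:1), 0.005 M, rt, dark, Ar; filter through Celite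
Reagents that add atoms: none
Why: Ag2O removes two electrons and two protons from one 2-methoxy-6-aryl-4-alkylphenol ring at a time (phenoxyl radical, then disproportionation or a second electron transfer) to give the para-quinone methide, whose exocyclic carbon is attacked by the primary hydroxyl of the C(OH)CH2OH unit three carbons away, restoring the phenol; the sequence then repeats on the second ring (written with the tosylate-side ring first, the order being immaterial). The closest known reaction type is the oxidation of 4-alkylphenols to para-quinone methides with intramolecular alcohol capture, by which seco-lignan diols become 2-aryl oxolanes. Each oxolane closes by a 5-exo-trig oxa-Michael addition, whereas the tertiary hydroxyl and the other primary hydroxyl could only form oxetanes. Each new C2 centre is controlled by the neighbouring C3 centre, the aryl group taking the face trans to the C3 hydroxymethyl group; because the benzylic ether ionises again in step 21, the tosylate-side C2 is finally fixed there under thermodynamic control and the TIPS-side C2 is erased. The step needs oxidation of the two biaryl phenols only and no oxidation beyond the ether stage: the isovanillyl ring is a tosylate with OMe para to its CH2, the guaiacyl oxygen is silylated, and 1.1 equiv of Ag2O per ring at high dilution should limit oxidation of the product C2–H and intermolecular capture.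

Step 21
Reactants: 27 5,5'-linked bis-oxolane tosylate TIPS ether
Product: 28 tetralin–oxolane biaryl with isovanillyl tosylate and 7-O-TIPS tetralin (oxolane 2S,3R,4S; tetralin 1S,2S,3S)
Conditions: TFA (5 vol%), CH2Cl2/HFIP (9:1), 0 °C; then NaHCO3, MeOH
Reagents that add atoms: none
Why: Acid isomerisation of a 2-(4-hydroxyaryl)oxolane to an aryltetralin by intramolecular Friedel–Crafts alkylation (the olivil to cycloolivil change): both benzylic ethers ionise to para-hydroxybenzyl cations, the TIPS-side cation is captured irreversibly by C6 of the guaiacyl ring para to OMe with the aryl group trans to the C2 hydroxymethyl (C1 set S), and the tosylate-side cation recloses to the trans oxolane because C6 of its ring is para to the electron-withdrawing tosyloxy group.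

Step 22
Reactants: 28 tetralin–oxolane biaryl with isovanillyl tosylate and 7-O-TIPS tetralin
Product: 29 tetralin–oxolane biaryl isovanillyl tosylate with free tetralin 7-OH
Conditions: Bu4NF (1.2 equiv), AcOH (1.2 equiv), THF, 0 °C
Reagents that add atoms: none
Why: Fluoride cleavage of the aryl silyl ether, buffered with acetic acid so that no phenoxide opens the benzylic ether; the tosylate is inert.

Step 23
Reactants: 29 tetralin–oxolane biaryl isovanillyl tosylate
Product: 30 CNP0252244.1
Conditions: Mg turnings (10 equiv), MeOH, rt, Ar; then aq. NH4Cl to pH 6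
Reagents that add atoms: none
Why: Reductive S–O cleavage of the aryl tosylate by electron transfer from magnesium in methanol at room temperature, chosen over hot hydroxide because the freed isovanillyl phenoxide would make its C6 nucleophilic toward a base-opened quinone methide.

**Compound list**
1 | 5-bromovanillin (3-bromo-4-hydroxy-5-methoxybenzaldehyde) | COc1cc(C=O)cc(Br)c1O | starting material
2 | 4-(benzyloxy)-3-bromo-5-methoxybenzaldehyde | COc1cc(C=O)cc(Br)c1OCc1ccccc1 | intermediate
3 | [4-(benzyloxy)-3-bromo-5-methoxyphenyl]methanol | COc1cc(CO)cc(Br)c1OCc1ccccc1 | intermediate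
4 | 2-(benzyloxy)-1-bromo-5-(bromomethyl)-3-methoxybenzene | COc1cc(CBr)cc(Br)c1OCc1ccccc1 | intermediate
5 | diethyl (S)-malate | CCOC(=O)C[C@H](O)C(=O)OCC | starting material
6 | diethyl (2S,3R)-3-{[4-(benzyloxy)-3-bromo-5-methoxyphenyl]methyl}-2-hydroxybutanedioate | CCOC(=O)[C@@H](O)[C@@H](Cc1cc(OC)c(OCc2ccccc2)c(Br)c1)C(=O)OCC | intermediate
7 | (2S,3R)-3-{[4-(benzyloxy)-3-bromo-5-methoxyphenyl]methyl}-2-hydroxybutanedioic acid | OC(=O)[C@@H](O)[C@@H](Cc1cc(OC)c(OCc2ccccc2)c(Br)c1)C(=O)O | intermediate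
8 | (2R)-3-[4-(benzyloxy)-3-bromo-5-methoxyphenyl]-2-[(2S,4S)-2-tert-butyl-5-oxo-1,3-dioxolan-4-yl]propanoic acid (cis-dioxolanone) | O=C1O[C@@H](C(C)(C)C)O[C@H]1[C@@H](Cc2cc(OC)c(OCc3ccccc3)c(Br)c2)C(=O)O | intermediate
9 | isovanillin (3-hydroxy-4-methoxybenzaldehyde) | COc1ccc(C=O)cc1O | starting material
10 | 5-formyl-2-methoxyphenyl 4-methylbenzenesulfonate | COc1ccc(C=O)cc1OS(=O)(=O)c1ccc(C)cc1 | intermediate
11 | 5-(hydroxymethyl)-2-methoxyphenyl 4-methylbenzenesulfonate | COc1ccc(CO)cc1OS(=O)(=O)c1ccc(C)cc1 | intermediate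
12 | 5-(bromomethyl)-2-methoxyphenyl 4-methylbenzenesulfonate | COc1ccc(CBr)cc1OS(=O)(=O)c1ccc(C)cc1 | intermediate
13 | (2R)-3-[4-(benzyloxy)-3-bromo-5-methoxyphenyl]-2-[(2S,4S)-2-tert-butyl-4-{[4-methoxy-3-(tosyloxy)phenyl]methyl}-5-oxo-1,3-dioxolan-4-yl]propanoic acid (new arylmethyl trans to tert-butyl) | O=C1O[C@@H](C(C)(C)C)O[C@@]1(Cc2ccc(OC)c(OS(=O)(=O)c3ccc(C)cc3)c2)[C@@H](Cc4cc(OC)c(OCc5ccccc5)c(Br)c4)C(=O)O | intermediate
14 | (2S,3S)-3-{[4-(benzyloxy)-3-bromo-5-methoxyphenyl]methyl}-2-{[4-methoxy-3-(tosyloxy)phenyl]methyl}butane-1,2,4-triol (fragment A) | COc1ccc(C[C@@](O)(CO)[C@H](CO)Cc2cc(OC)c(OCc3ccccc3)c(Br)c2)cc1OS(=O)(=O)c1ccc(C)cc1 | intermediate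
15 | vanillin | COc1cc(C=O)ccc1O | starting material
16 | 3-methoxy-4-[(triisopropylsilyl)oxy]benzaldehyde | COc1cc(C=O)ccc1O[Si](C(C)C)(C(C)C)C(C)C | intermediate
17 | {3-methoxy-4-[(triisopropylsilyl)oxy]phenyl}methanol | COc1cc(CO)ccc1O[Si](C(C)C)(C(C)C)C(C)C | intermediate
18 | [4-(bromomethyl)-2-methoxyphenoxy]triisopropylsilane | COc1cc(CBr)ccc1O[Si](C(C)C)(C(C)C)C(C)C | intermediate
19 | (2R)-3-[4-(benzyloxy)-3-bromo-5-methoxyphenyl]-2-[(2S,4S)-2-tert-butyl-4-({3-methoxy-4-[(triisopropylsilyl)oxy]phenyl}methyl)-5-oxo-1,3-dioxolan-4-yl]propanoic acid | O=C1O[C@@H](C(C)(C)C)O[C@@]1(Cc2ccc(O[Si](C(C)C)(C(C)C)C(C)C)c(OC)c2)[C@@H](Cc4cc(OC)c(OCc5ccccc5)c(Br)c4)C(=O)O | intermediate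
20 | (2S,3S)-3-{[4-(benzyloxy)-3-bromo-5-methoxyphenyl]methyl}-2-({3-methoxy-4-[(triisopropylsilyl)oxy]phenyl}methyl)butane-1,2,4-triol (fragment B) | COc1cc(C[C@@](O)(CO)[C@H](CO)Cc2cc(OC)c(OCc3ccccc3)c(Br)c2)ccc1O[Si](C(C)C)(C(C)C)C(C)C | intermediate
21 | pinacol boronate of fragment B (Bpin in place of Br in 20) | COc1cc(C[C@@](O)(CO)[C@H](CO)Cc2cc(OC)c(OCc3ccccc3)c(B4OC(C)(C)C(C)(C)O4)c2)ccc1O[Si](C(C)C)(C(C)C)C(C)C | intermediate
22 | 5,5'-linked biaryl bis-triol, both biaryl oxygens benzylated, isovanillyl tosylate on one half and guaiacyl TIPS ether on the other | COc1ccc(C[C@@](O)(CO)[C@H](CO)Cc2cc(OC)c(OCc3ccccc3)c(-c4cc(C[C@@H](CO)[C@](O)(CO)Cc5ccc(O[Si](C(C)C)(C(C)C)C(C)C)c(OC)c5)cc(OC)c4OCc6ccccc6)c2)cc1OS(=O)(=O)c1ccc(C)cc1 | intermediate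
23 | acyclic 5,5'-biaryl bis-triol with both biaryl phenols free (key-step precursor) | COc1ccc(C[C@@](O)(CO)[C@H](CO)Cc2cc(OC)c(O)c(-c4cc(C[C@@H](CO)[C@](O)(CO)Cc5ccc(O[Si](C(C)C)(C(C)C)C(C)C)c(OC)c5)cc(OC)c4O)c2)cc1OS(=O)(=O)c1ccc(C)cc1 | intermediate
24 | first quinone methide (tosylate-side biaryl ring oxidised, other half unchanged) | COc1ccc(C[C@@](O)(CO)[C@H](CO)C=C2C=C(OC)C(=O)C(c4cc(C[C@@H](CO)[C@](O)(CO)Cc5ccc(O[Si](C(C)C)(C(C)C)C(C)C)c(OC)c5)cc(OC)c4O)=C2)cc1OS(=O)(=O)c1ccc(C)cc1 | intermediate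
25 | mono-oxolane (tosylate-side oxolane closed, TIPS-side half acyclic) | COc1ccc(C[C@@]2(O)CO[C@H](c3cc(OC)c(O)c(-c4cc(C[C@@H](CO)[C@](O)(CO)Cc5ccc(O[Si](C(C)C)(C(C)C)C(C)C)c(OC)c5)cc(OC)c4O)c3)[C@H]2CO)cc1OS(=O)(=O)c1ccc(C)cc1 | intermediate
26 | second quinone methide (TIPS-side biaryl ring oxidised, tosylate-side oxolane in place) | COc1ccc(C[C@@]2(O)CO[C@H](c3cc(OC)c(O)c(C4=CC(=C[C@@H](CO)[C@](O)(CO)Cc5ccc(O[Si](C(C)C)(C(C)C)C(C)C)c(OC)c5)C=C(OC)C4=O)c3)[C@H]2CO)cc1OS(=O)(=O)c1ccc(C)cc1 | intermediate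
27 | 5,5'-linked bis-oxolane, each ring (2S,3R,4S), isovanillyl tosylate and guaiacyl TIPS ether | COc1ccc(C[C@@]2(O)CO[C@H](c3cc(OC)c(O)c(-c4cc([C@H]5OC[C@](O)(Cc6ccc(O[Si](C(C)C)(C(C)C)C(C)C)c(OC)c6)[C@@H]5CO)cc(OC)c4O)c3)[C@H]2CO)cc1OS(=O)(=O)c1ccc(C)cc1 | intermediate
28 | tetralin–oxolane biaryl, oxolane (2S,3R,4S) with isovanillyl tosylate, tetralin (1S,2S,3S) with 7-O-TIPS | COc1ccc(C[C@@]2(O)CO[C@H](c3cc(OC)c(O)c(-c4cc([C@H]5c6cc(O[Si](C(C)C)(C(C)C)C(C)C)c(OC)cc6C[C@@](O)(CO)[C@@H]5CO)cc(OC)c4O)c3)[C@H]2CO)cc1OS(=O)(=O)c1ccc(C)cc1 | intermediate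
29 | tetralin–oxolane biaryl, isovanillyl tosylate, tetralin 7-OH free | COc1ccc(C[C@@]2(O)CO[C@H](c3cc(OC)c(O)c(-c4cc([C@H]5c6cc(O)c(OC)cc6C[C@@](O)(CO)[C@@H]5CO)cc(OC)c4O)c3)[C@H]2CO)cc1OS(=O)(=O)c1ccc(C)cc1 | intermediate
30 | CNP0252244.1 | COc1ccc(C[C@@]2(O)CO[C@H](c3cc(OC)c(O)c(-c4cc([C@H]5c6cc(O)c(OC)cc6C[C@@](O)(CO)[C@@H]5CO)cc(OC)c4O)c3)[C@H]2CO)cc1O | target

**Step count**
Total: 23 steps. Longest linear sequence: 15 steps (steps 1–6 and 15–23, from 5-bromovanillin).

**Steps most likely to fail**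

1. Step 20. The first-formed oxolane carries a para-hydroxybenzylic C2–H that can be oxidised further, the biphenol can couple oxidatively, and the second closure can stall or lose the quinone methide to intermolecular capture. The fallback closes each oxolane on a monomeric phenol and makes the biaryl bond last. It sets out from 14 and 21. Selective debenzylation of 14 (BCl3, pentamethylbenzene, CH2Cl2, −78 °C) should give the bromophenol triol F1, and Ag2O (1.1 equiv) should close it to the bromo oxolane F2. Hydrogenolysis of 21 (H2, Pd/C) should give the boronate phenol triol F3, and DDQ (1.05 equiv, dioxane, rt) should close it to the oxolane boronate F4. Suzuki–Miyaura coupling of F2 with F4 (Pd(dppf)Cl2, K3PO4, dioxane/H2O) comes back to the route at 27.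

2. Step 21. Chemoselectivity between the two oxolanes can be lost: the tosylated ring can be attacked at its ipso carbon para to OMe, followed by a 1,2-shift, so that a second tetralin forms, or the cations can be drained by other nucleophiles. The fallback forms the tetralin on fragment B alone, where no second benzylic ether exists. It sets out from 20. Debenzylation (BCl3, pentamethylbenzene, −78 °C) should give the bromophenol triol F5. Ag2O followed by TFA in the same flask should give the bromo aryltetralin F6. Miyaura borylation then gives the tetralin boronate F7. Suzuki–Miyaura coupling with 14 gives the biaryl mono(benzyl ether) F8, and hydrogenolysis gives the bisphenol F9. A single Ag2O cycloetherification (1.1 equiv) on the acyclic half comes back to the route at 28.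

3. Step 18. The electron-rich ortho-alkoxy boronate can protodeboronate, and the two polyols can couple slowly through poor solubility or coordination to palladium. The fallback couples before the reduction. It sets out from 19. Miyaura borylation should give the dioxolanone boronate F10. Coupling with 13 under water-free conditions (Pd(dppf)Cl2, powdered K3PO4, dioxane, 80 °C) should give the biaryl bis-dioxolanone diacid F11. One LiAlH4 reduction of both halves comes back to the route at 22.

**Further compounds**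
F1 | step 20 | (2S,3S)-3-[(3-bromo-4-hydroxy-5-methoxyphenyl)methyl]-2-{[4-methoxy-3-(tosyloxy)phenyl]methyl}butane-1,2,4-triol | COc1ccc(C[C@@](O)(CO)[C@H](CO)Cc2cc(OC)c(O)c(Br)c2)cc1OS(=O)(=O)c1ccc(C)cc1
F2 | step 20 | (2S,3R,4S)-2-(3-bromo-4-hydroxy-5-methoxyphenyl)-3-(hydroxymethyl)-4-{[4-methoxy-3-(tosyloxy)phenyl]methyl}oxolan-4-ol | COc1ccc(C[C@@]2(O)CO[C@H](c3cc(OC)c(O)c(Br)c3)[C@H]2CO)cc1OS(=O)(=O)c1ccc(C)cc1
F3 | step 20 | debenzylated boronate triol of fragment B (free phenol ortho to Bpin) | COc1cc(C[C@@](O)(CO)[C@H](CO)Cc2cc(OC)c(O)c(B3OC(C)(C)C(C)(C)O3)c2)ccc1O[Si](C(C)C)(C(C)C)C(C)C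
F4 | step 20 | (2S,3R,4S)-oxolane boronate of fragment B | COc1cc(C[C@@]2(O)CO[C@H](c3cc(OC)c(O)c(B4OC(C)(C)C(C)(C)O4)c3)[C@H]2CO)ccc1O[Si](C(C)C)(C(C)C)C(C)C
F5 | step 21 | (2S,3S)-3-[(3-bromo-4-hydroxy-5-methoxyphenyl)methyl]-2-({3-methoxy-4-[(triisopropylsilyl)oxy]phenyl}methyl)butane-1,2,4-triol | COc1cc(C[C@@](O)(CO)[C@H](CO)Cc2cc(OC)c(O)c(Br)c2)ccc1O[Si](C(C)C)(C(C)C)C(C)C
F6 | step 21 | (1S,2S,3S)-1-(3-bromo-4-hydroxy-5-methoxyphenyl)-2,3-bis(hydroxymethyl)-6-methoxy-7-[(triisopropylsilyl)oxy]tetralin-3-ol | COc1cc([C@H]2c3cc(O[Si](C(C)C)(C(C)C)C(C)C)c(OC)cc3C[C@@](O)(CO)[C@@H]2CO)cc(Br)c1O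
F7 | step 21 | pinacol boronate of the aryltetralin (Bpin in place of Br in F6) | COc1cc([C@H]2c3cc(O[Si](C(C)C)(C(C)C)C(C)C)c(OC)cc3C[C@@](O)(CO)[C@@H]2CO)cc(B4OC(C)(C)C(C)(C)O4)c1O
F8 | step 21 | biaryl of acyclic fragment A (biaryl oxygen benzylated) and the aryltetralin (biaryl phenol free) | COc1ccc(C[C@@](O)(CO)[C@H](CO)Cc2cc(OC)c(OCc3ccccc3)c(-c4cc([C@H]5c6cc(O[Si](C(C)C)(C(C)C)C(C)C)c(OC)cc6C[C@@](O)(CO)[C@@H]5CO)cc(OC)c4O)c2)cc1OS(=O)(=O)c1ccc(C)cc1
F9 | step 21 | biaryl bisphenol of acyclic fragment A and the aryltetralin | COc1ccc(C[C@@](O)(CO)[C@H](CO)Cc2cc(OC)c(O)c(-c4cc([C@H]5c6cc(O[Si](C(C)C)(C(C)C)C(C)C)c(OC)cc6C[C@@](O)(CO)[C@@H]5CO)cc(OC)c4O)c2)cc1OS(=O)(=O)c1ccc(C)cc1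
F10 | step 18 | pinacol boronate of dioxolanone acid 19 (Bpin in place of Br) | O=C1O[C@@H](C(C)(C)C)O[C@@]1(Cc2ccc(O[Si](C(C)C)(C(C)C)C(C)C)c(OC)c2)[C@@H](Cc4cc(OC)c(OCc5ccccc5)c(B6OC(C)(C)C(C)(C)O6)c4)C(=O)O
F11 | step 18 | 5,5'-linked biaryl bis-dioxolanone diacid (halves of 13 and 19 joined at the former C–Br carbons) | O=C1O[C@@H](C(C)(C)C)O[C@@]1(Cc2ccc(OC)c(OS(=O)(=O)c3ccc(C)cc3)c2)[C@@H](Cc4cc(OC)c(OCc5ccccc5)c(-c6cc(C[C@@H](C(=O)O)[C@]7(Cc8ccc(O[Si](C(C)C)(C(C)C)C(C)C)c(OC)c8)O[C@H](C(C)(C)C)OC7=O)cc(OC)c6OCc9ccccc9)c4)C(=O)O
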